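## Retrosynthetic overview

- The target is (2S)-7-hydroxy-4'-methoxy-6,8-diprenylflavanone. Ring C and its only stereocentre (C2) are made last, by closing the O1–C2 bond of an achiral 2'-hydroxychalcone with a chalcone isomerase (enzyme class: chalcone–flavanone isomerase, an intramolecular lyase, EC 5.5.1.6).
- Enabling feature: O1 sits on C8a of ring A, ortho to the C4 ketone, so in the ring-opened form C2 is the β-carbon of an aryl enone (chain O1–C8a–C4a–C4–C3–C2). Ring A has the 7-OH/5-H (6'-deoxy, isoliquiritigenin-type) pattern that legume (type 2) chalcone isomerases accept and that keeps the uncatalysed closure slow.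
- The chalcone comes from a Claisen–Schmidt condensation (C2–C3 unit formed as C=C) of a bis-MOM-protected 3,5-diprenylacetophenone with 4-methoxybenzaldehyde, followed by MOM removal.
- Both prenyl groups (C6, C8) come from a twofold Stille coupling on the 3,5-diiodide of 2,4-dihydroxyacetophenone.
- Ring order: rings A and B are bought as arenes; ring C is the only ring formed (step 6).

Key step: step 6

Assumption: a purified recombinant legume (type 2) chalcone isomerase, such as the Medicago sativa enzyme expressed in Escherichia coli, is treated as an accessible catalyst; its preparation is not counted as a step.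

## Route

Step 1
Reactants: 1 2,4-dihydroxyacetophenone
Product: 2 1-(2,4-dihydroxy-3,5-diiodophenyl)ethanone
Conditions: NIS (2.1 equiv), TFA (10 mol%), MeCN, 0 °C to rt
Reagents that add atoms: N-iodosuccinimide, O=C1CCC(=O)N1I
Why: Electrophilic aromatic substitution: C3 and C5 of the resorcinol ring are each ortho or para to both hydroxyl groups, whereas C6 is meta to both and next to the acetyl group, so two equivalents of NIS should iodinate exactly the two carbons that will carry the prenyl groups.

Step 2
Reactants: 2 1-(2,4-dihydroxy-3,5-diiodophenyl)ethanone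
Product: 3 1-[3,5-diiodo-2,4-bis(methoxymethoxy)phenyl]ethanone
Conditions: NaH (2.3 equiv), MOMCl (2.5 equiv), DMF, 0 °C to rt
Reagents that add atoms: chloromethyl methyl ether, COCCl
Why: Williamson-type O-alkylation of both phenoxides with MOMCl should give the bis-acetal, which keeps acidic phenols out of the Stille and aldol steps and can be removed later under mild acid.

Step 3
Reactants: 3 1-[3,5-diiodo-2,4-bis(methoxymethoxy)phenyl]ethanone; 4 tributyl(3-methylbut-2-en-1-yl)stannane
Product: 5 1-[2,4-bis(methoxymethoxy)-3,5-bis(3-methylbut-2-en-1-yl)phenyl]ethanone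
Conditions: 4 (2.6 equiv), Pd(PPh3)4 (10 mol%), DMF, 95 °C, argon
Reagents that add atoms: none
Why: Twofold Migita–Kosugi–Stille coupling: oxidative addition of zerovalent palladium into each C–I bond, transmetalation from the allylic stannane at its tin-bearing carbon and reductive elimination should give the linear 3-methylbut-2-enyl groups at C3 and C5, a reaction type with close precedent for the prenylation of oxygenated aryl iodides.

Step 4
Reactants: 5 1-[2,4-bis(methoxymethoxy)-3,5-bis(3-methylbut-2-en-1-yl)phenyl]ethanone; 6 4-methoxybenzaldehyde
Product: 8 (E)-1-[2,4-bis(methoxymethoxy)-3,5-bis(3-methylbut-2-en-1-yl)phenyl]-3-(4-methoxyphenyl)prop-2-en-1-one, via aldol adduct 7 (not isolated)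
Conditions: 6 (1.2 equiv), KOH (5 equiv, 50% aq.), EtOH, rt
Reagents that add atoms: none
Why: Claisen–Schmidt condensation: the methyl ketone enolate adds to the non-enolizable aldehyde and the aldol adduct 7 loses water by an E1cB pathway to the conjugated, thermodynamically preferred E-enone, while the MOM ethers and prenyl groups are inert to aqueous KOH.

Step 5
Reactants: 8 (E)-1-[2,4-bis(methoxymethoxy)-3,5-bis(3-methylbut-2-en-1-yl)phenyl]-3-(4-methoxyphenyl)prop-2-en-1-one
Product: 9 (E)-1-[2,4-dihydroxy-3,5-bis(3-methylbut-2-en-1-yl)phenyl]-3-(4-methoxyphenyl)prop-2-en-1-one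
Conditions: 3 M aq. HCl/MeOH (1:4), 45 °C, dark, stopped at full conversion; chromatography
Reagents that add atoms: none
Why: Acid-catalysed cleavage of the two methoxymethyl acetals (transacetalization to methanol, precedented on C-prenylated chalcones) should free both phenols, and mild temperature and short time are chosen because the same acid could add a phenol to a neighbouring prenyl group or close ring C racemically, so 9 is purified before the enzymatic step.

Step 6
Reactants: 9 (E)-1-[2,4-dihydroxy-3,5-bis(3-methylbut-2-en-1-yl)phenyl]-3-(4-methoxyphenyl)prop-2-en-1-one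
Product: 11 (2S)-7-hydroxy-2-(4-methoxyphenyl)-6,8-bis(3-methylbut-2-en-1-yl)chroman-4-one, via enol 10 (not isolated)
Conditions: recombinant type 2 chalcone isomerase (EC 5.5.1.6, Medicago sativa enzyme, 1–2 mol%), KH2PO4/K2HPO4 buffer (50 mM, pH 7.5), 10% v/v DMSO, 2-hydroxypropyl-β-cyclodextrin, 25 °C, dark
Reagents that add atoms: none
Why: Proposed new method: chalcone isomerases have not been shown to accept 3',5'-di-C-prenylated 4-O-methylchalcones, the closest known reaction being the cyclization of isoliquiritigenin (4,2',4'-trihydroxychalcone, same ring A hydroxylation pattern) to (2S)-liquiritigenin by type 2 chalcone isomerase; mechanistically the enzyme binds the chalcone with its 2'-oxygen ionized, this phenoxide adds to the β-carbon of the enone (intramolecular oxa-Michael addition) to give the enzyme-bound enol(ate) 10, held by hydrogen bonds to the carbonyl oxygen, and protonation at C3 releases ketone 11. Ring C (the dihydropyranone) closes in the 6-endo-trig mode. The new stereocentre C2 is set under catalyst control: the active-site cleft holds the cinnamoyl arm in the one conformation in which the phenoxide reaches a single face of the β-carbon, the face that gives (2S) in the flavanones made by this enzyme class, and the substrate has no stereocentre to compete. The step needs enantioface selectivity over the racemic background closure, which the substrate secures because it belongs to the 6'-deoxy series (C5–H in the product): its only ortho hydroxyl is tied up in a hydrogen bond to the ketone, so spontaneous cyclization near neutral pH should be slow relative to the enzymatic one. It also needs chemoselectivity, which neutral buffer provides: the 4'-hydroxyl cannot reach the enone, and the two prenyl groups, which could cyclize onto the neighbouring phenols under acid, are inert. DMSO and cyclodextrin address the low solubility of the lipophilic substrate, and a small panel of legume enzymes would be screened in case the prenyl groups clash with the wall of the ring A pocket.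

## Compound list

1 | 2,4-dihydroxyacetophenone | CC(=O)c1ccc(O)cc1O | starting material
2 | 1-(2,4-dihydroxy-3,5-diiodophenyl)ethanone | CC(=O)c1cc(I)c(O)c(I)c1O | intermediate
3 | 1-[3,5-diiodo-2,4-bis(methoxymethoxy)phenyl]ethanone | CC(=O)c1cc(I)c(OCOC)c(I)c1OCOC | intermediate
4 | tributyl(3-methylbut-2-en-1-yl)stannane | CCCC[Sn](CCCC)(CCCC)CC=C(C)C | starting material
5 | 1-[2,4-bis(methoxymethoxy)-3,5-bis(3-methylbut-2-en-1-yl)phenyl]ethanone | CC(=O)c1cc(CC=C(C)C)c(OCOC)c(CC=C(C)C)c1OCOC | intermediate
6 | 4-methoxybenzaldehyde | COc1ccc(C=O)cc1 | starting material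
7 | aldol adduct: racemic 3-hydroxy-1-[2,4-bis(methoxymethoxy)-3,5-bis(3-methylbut-2-en-1-yl)phenyl]-3-(4-methoxyphenyl)propan-1-one | COc1ccc(C(O)CC(=O)c2cc(CC=C(C)C)c(OCOC)c(CC=C(C)C)c2OCOC)cc1 | intermediate
8 | (E)-1-[2,4-bis(methoxymethoxy)-3,5-bis(3-methylbut-2-en-1-yl)phenyl]-3-(4-methoxyphenyl)prop-2-en-1-one | COc1ccc(/C=C/C(=O)c2cc(CC=C(C)C)c(OCOC)c(CC=C(C)C)c2OCOC)cc1 | intermediate
9 | (E)-1-[2,4-dihydroxy-3,5-bis(3-methylbut-2-en-1-yl)phenyl]-3-(4-methoxyphenyl)prop-2-en-1-one | COc1ccc(/C=C/C(=O)c2cc(CC=C(C)C)c(O)c(CC=C(C)C)c2O)cc1 | intermediate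
10 | enzyme-bound enol drawn in its neutral form: (2S)-2-(4-methoxyphenyl)-6,8-bis(3-methylbut-2-en-1-yl)-2H-chromene-4,7-diol | COc1ccc([C@@H]2C=C(O)c3cc(CC=C(C)C)c(O)c(CC=C(C)C)c3O2)cc1 | intermediate
11 | (2S)-7-hydroxy-2-(4-methoxyphenyl)-6,8-bis(3-methylbut-2-en-1-yl)chroman-4-one | COc1ccc([C@@H]2CC(=O)c3cc(CC=C(C)C)c(O)c(CC=C(C)C)c3O2)cc1 | target

## Step count and risks

Total step count: 6. Longest linear sequence: 6 steps (from 1).

Steps most likely to fail:

1. Step 6 (proposed method). The enzyme may fail to turn over the substrate, through steric clash of the two prenyl groups in the ring A pocket or through poor solubility, leaving only slow racemic background closure and low enantiomeric purity. The fallback sets out from 9 and comes back at 11. Chalcone 9 would be closed without stereocontrol by NaOAc in refluxing EtOH (reversible base-mediated oxa-Michael addition) to racemic 7-hydroxy-2-(4-methoxyphenyl)-6,8-bis(3-methylbut-2-en-1-yl)chroman-4-one F1. The enantiomers would then be separated by preparative HPLC on an amylose tris(3,5-dimethylphenylcarbamate) stationary phase to give 11. The (2R)-enantiomer would be set aside, or reopened to 9 with KOH in EtOH for another cycle.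

2. Step 3. The second coupling at the doubly ortho-substituted C3 iodide may be incomplete, protodeiodination may compete, or allylic transposition during transmetalation may give 1,1-dimethylallyl groups. The fallback sets out from 1 and comes back at 5, building the prenyl groups by sigmatropic rearrangement and olefin metathesis instead of cross-coupling. Compound 1 would be O-allylated twice (allyl bromide, K2CO3, DMF, 60 °C) to 1-[2,4-bis(prop-2-en-1-yloxy)phenyl]ethanone F2. Heating in N,N-diethylaniline at about 200 °C should bring about a double aromatic Claisen rearrangement to 1-[2,4-dihydroxy-3,5-di(prop-2-en-1-yl)phenyl]ethanone F3; every ortho or ortho-then-para pathway converges on this compound, because an unsubstituted allyl group is unchanged by one or two allylic transpositions. Protection with MOMCl and NaH in DMF would give 1-[2,4-bis(methoxymethoxy)-3,5-di(prop-2-en-1-yl)phenyl]ethanone F4. Cross-metathesis with 2-methylbut-2-ene (second-generation Grubbs catalyst, RuCl2(=CHPh)(PCy3)(H2IMes), CH2Cl2, 40 °C) would convert both allyl groups into prenyl groups and return the route at 5.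

3. Step 5. The liberated phenols may add to the prenyl double bonds under acid (2,2-dimethylchroman formation), and ring C may close racemically under acid. The fallback sets out from 2 and comes back at 9, and never protects the phenols, so that no acid is applied to a prenylated phenol. Stille coupling of the free diiodide 2 with 4 (Pd(PPh3)4, DMF, 95 °C) would give 1-[2,4-dihydroxy-3,5-bis(3-methylbut-2-en-1-yl)phenyl]ethanone F5. Its trianion (LiN(SiMe3)2, 4 equiv, THF, −78 °C to rt) would be condensed with 6 to the aldol adduct 3-hydroxy-1-[2,4-dihydroxy-3,5-bis(3-methylbut-2-en-1-yl)phenyl]-3-(4-methoxyphenyl)propan-1-one F6. F6 is formed in the flask and should dehydrate there on warming (E1cB) to give 9 after NH4Cl work-up.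

Further compounds

F1 | step 6 | racemic 7-hydroxy-2-(4-methoxyphenyl)-6,8-bis(3-methylbut-2-en-1-yl)chroman-4-one | COc1ccc(C2CC(=O)c3cc(CC=C(C)C)c(O)c(CC=C(C)C)c3O2)cc1
F2 | step 3 | 1-[2,4-bis(prop-2-en-1-yloxy)phenyl]ethanone | CC(=O)c1ccc(OCC=C)cc1OCC=C
F3 | step 3 | 1-[2,4-dihydroxy-3,5-di(prop-2-en-1-yl)phenyl]ethanone | CC(=O)c1cc(CC=C)c(O)c(CC=C)c1O
F4 | step 3 | 1-[2,4-bis(methoxymethoxy)-3,5-di(prop-2-en-1-yl)phenyl]ethanone | CC(=O)c1cc(CC=C)c(OCOC)c(CC=C)c1OCOC
F5 | step 5 | 1-[2,4-dihydroxy-3,5-bis(3-methylbut-2-en-1-yl)phenyl]ethanone | CC(=O)c1cc(CC=C(C)C)c(O)c(CC=C(C)C)c1O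
F6 | step 5 | racemic 3-hydroxy-1-[2,4-dihydroxy-3,5-bis(3-methylbut-2-en-1-yl)phenyl]-3-(4-methoxyphenyl)propan-1-one | COc1ccc(C(O)CC(=O)c2cc(CC=C(C)C)c(O)c(CC=C(C)C)c2O)cc1
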